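Late in the elm run, between 45 min and 100 min, Z falls by 2.18 mM min⁻¹, while between 4.0 min and 20 min it fell by 1.18 mM min⁻¹. So this flask, in which substrate Z and reagent L become product Q over catalyst E, runs faster on less Z and L.

| flask | Z | L | E | Q | time |
|---|---|---|---|---|---|
| elm | 300 mM | 450 mM | 6.00 mM |  |  |
| maple | 180 mM | 330 mM | 6.00 mM |  |  |
| cedar | 600 mM | 450 mM | 6.00 mM |  |  |
| birch | 300 mM | 1400 mM | 6.00 mM |  |  |
| larch | 300 mM | 450 mM | 6.00 mM | 150 mM | 100 min |

- Overall: Z + L -> Q, with E as catalyst.
- Constant volume, constant temperature.
- What is held in complexes is read along with the free species.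
- "The second partner" is L.
- An order is taken over about fifteen percent of the charge, up and down.

* the exponent of [Z] in the starting rate at the charge of the elm run (at the point where two percent of the Z have become Q) (one fixed amount of Q, the same in the runs compared)
* the exponent of [L] in the starting rate at the charge of the elm run (at the point where two percent of the Z have become Q)
* the maple run starts with 120 mM less of Z and of L than the elm run, and with no Q. Compared where both hold the same amount of Z, once fifteen percent of what the maple run was charged with has turned into Q, is the maple run faster, slower or alike (within a tenth)?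
* Z in the larch run at 100 min, as a share of the Z charged
* which of these the readings show (the product speeds the reaction / two substrates go astray together / the second partner ties up the catalyst / the product binds the second partner)

- elm run (time / min: [Z] / mM): 4.0: 294.9; 8.9: 288.0; 20: 276.0; 45: 229.0; 100: 109.0
- maple run (time / min: [Z] / mM): 4.0: 177.7; 8.9: 170.7; 20: 159.2; 45: 133.7; 100: 79.5
- cedar run (time / min: [Z] / mM): 4.0: 591.6; 8.9: 584.0; 20: 567.5; 45: 460.6; 100: 232.4
- birch run (time / min: [Z] / mM): 4.0: 292.5; 8.9: 282.4; 20: 252.6; 45: 90.3; 100: 0

(standard deviation of a reading: 2 mM)

Read this table column against column. Over the same early window, the maple run loses 1.16 mM min⁻¹ and the cedar run 1.51 mM min⁻¹, so the early rate responds weakly to the charge, although cedar holds twice the Z of elm. Late, cedar loses 4.15 mM min⁻¹, which is twice the elm rate.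

I therefore read two routes side by side: a catalyst route of nearly steady rate b, and a route fed by Q itself (the field's autocatalysis), taken as proportional to Q, Z and L. In elm, Q stands near 14.6 mM in the early window and near 131 mM in the late one. Two windows give two unknowns. The second is the feed time τ, the time constant with which Q would make more Q at the Z and L charged to elm, 38.9 min. The first is 0.837 mM min⁻¹, which means each E turns over once in 7.17 min.

Held against the cedar run with the same b, τ gives 4.12 mM min⁻¹ in the late window, beside the reading of 4.15 mM min⁻¹.

Now I use τ as my own reckoning. At the elm charge with 6.00 mM of Q, the fed route adds 0.154 mM min⁻¹, a share of 15.5%. That share is each order's part from the fed route, and the catalyst route adds its own small order on top. When the maple run and the elm run hold equal Z they hold equal L too, but elm holds 120 mM more Q, so maple is slower. The larch run starts with 150 mM of Q, so its fed route gives 3.86 mM min⁻¹ against b, and its start rate is 4.69 mM min⁻¹. At that rate the Z charged would last 63.9 min, but that rate does not hold, as Q rises while Z and L fall, so I take this time as a scale and not as the end of the run.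

The forecast, from “All runs then speed up as Q builds, and the speed-up grows with Z and L.”, gives orders of 0.22 and 0.2, maple slower, 9% of Z left in larch, and "the product speeds the reaction".

    E + Z → EZ (3.738 M⁻¹ min⁻¹)
    EZ + L → Vo (4.044 M⁻¹ min⁻¹)
    Vo → Q + E (0.1710 min⁻¹)
    Z + L + Q → 2 Q (0.2370 M⁻² min⁻¹)

The larch run keeps 7.10% of its Z at 100 min. The orders are 0.29 and 0.25, maple is slower at a rate ratio of 0.44, and the answer is "the product speeds the reaction". Removing the step in which Q joins Z and L moves the readings by 46 scatter units, root mean square. In the elm run, the τ of 38.9 min that I read gives 0.154 mM min⁻¹ of the 1.0 mM min⁻¹ of product formation at 6.00 mM of Q. In the birch run, with L at 1400 mM, the constant of that step gives a feed time of 10.0 min at the charge, and at 6.00 mM of Q, with Z and L lowered by that amount, the fed route supplies 0.583 mM min⁻¹ of the 1.4 mM min⁻¹ of product formation there.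

The data were computed for substances that don't exist; the scatter is artificial.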